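**Plan**

- Numbering: the lactone is C9(=O)–C8–C8'–C9'H2–O, C7 is the guaiacyl CH2 on C8 and C7' is the veratryl carbinol on C8'. The target is the 8R,8'R,7'S isomer with the two ring substituents trans.
- Retrosynthesis: the C7' alcohol goes back to the aryl ketone. The C8'–C9' bond and the lactone O–C9 bond are then cut together (formaldehyde plus an acyclic γ-keto ester), and last the C8–C8' bond (imide enolate plus α-bromo ketone).
- Enabling feature: C9' is an isolated oxygen-bearing CH2 on C8'. With C7' as a ketone, C8' is its only enolisable α-carbon, so it can be made nucleophilic selectively and stays epimerisable after the γ-lactone, the only ring formed, has closed.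
- Forward: dihydroferulic acid is silylated and loaded on an oxazolidinone, the chain is joined at C8–C8' by alkylation, and the auxiliary is exchanged for a methyl ester. Formaldehyde then adds C9' and the lactone closes in the same operation; ketone reduction and desilylation finish the synthesis.
- Stereochemistry: C8 (R) comes from the (S)-4-benzyl-oxazolidinone in the alkylation, C8' (R) from thermodynamic trans equilibration against C8, and C7' (S) from Felkin–Anh hydride delivery to the ketone.
- Remark: the phenol is carried as its triisopropylsilyl ether, because it must pass alkaline hydroperoxide and amidine base and still leave with buffered fluoride.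

Key step: step 6

Step 1
Reactants: 1 dihydroferulic acid
Product: 3 3-[3-methoxy-4-(triisopropylsilyloxy)phenyl]propanoic acid, via bis-silyl ester 2 (not isolated)
Conditions: i-Pr3SiCl (2.4 equiv), imidazole, DMF, rt; then K2CO3, MeOH/THF/H2O, rt; 1 M HCl work-up
Reagents that add atoms: chlorotriisopropylsilane, CC(C)[Si](Cl)(C(C)C)C(C)C
Why: O-silylation of both acidic hydroxyls followed by selective solvolysis of the far more labile silyl ester is routine and should leave only the hindered aryl silyl ether in place.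

Step 2
Reactants: 3 3-[3-methoxy-4-(triisopropylsilyloxy)phenyl]propanoic acid, 4 (S)-4-benzyl-2-oxazolidinone
Product: 6 (S)-4-benzyl-3-{3-[3-methoxy-4-(triisopropylsilyloxy)phenyl]propanoyl}oxazolidin-2-one, via mixed pivalic anhydride 5 (not isolated)
Conditions: t-BuCOCl, NEt3, THF, −20 °C; then 4, LiCl, −20 °C to rt
Reagents that add atoms: none
Why: N-acylation of the oxazolidinone through a mixed pivalic anhydride under LiCl/NEt3 activation is the standard way to load an Evans auxiliary, the nucleophile attacking the less hindered acyl carbon of 5.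

Step 3
Reactants: 6 (S)-4-benzyl-3-{3-[3-methoxy-4-(triisopropylsilyloxy)phenyl]propanoyl}oxazolidin-2-one, 7 2-bromo-1-(3,4-dimethoxyphenyl)ethanone
Product: 9 (S)-4-benzyl-3-{(R)-4-(3,4-dimethoxyphenyl)-2-[3-methoxy-4-(triisopropylsilyloxy)benzyl]-4-oxobutanoyl}oxazolidin-2-one, via sodium Z-enolate 8 (not isolated)
Conditions: NaN(SiMe3)2, THF, −78 °C; then 7, −78 to −40 °C
Reagents that add atoms: none
Why: In this Evans asymmetric alkylation the chelated Z-enolate 8 is shielded on one face by the C4 benzyl group of the (S)-auxiliary, so the highly SN2-reactive α-bromo ketone should enter from the open face and set C8 as R.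

Step 4
Reactants: 9 (S)-4-benzyl-3-{(R)-4-(3,4-dimethoxyphenyl)-2-[3-methoxy-4-(triisopropylsilyloxy)benzyl]-4-oxobutanoyl}oxazolidin-2-one
Product: 11 (R)-4-(3,4-dimethoxyphenyl)-2-[3-methoxy-4-(triisopropylsilyloxy)benzyl]-4-oxobutanoic acid, via lithium percarboxylate 10 (not isolated)
Conditions: LiOH, 30% H2O2, THF/H2O (3:1), 0 °C; then aq. Na2SO3; 1 M HCl to pH 3
Reagents that add atoms: hydrogen peroxide (acting as LiOOH), OO
Why: Hydroperoxide cleavage of an Evans imide attacks the exocyclic carbonyl selectively and without epimerising C8, the percarboxylate being reduced to the acid by sulfite while the auxiliary is released intact.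

Step 5
Reactants: 11 (R)-4-(3,4-dimethoxyphenyl)-2-[3-methoxy-4-(triisopropylsilyloxy)benzyl]-4-oxobutanoic acid
Product: 12 methyl (R)-4-(3,4-dimethoxyphenyl)-2-[3-methoxy-4-(triisopropylsilyloxy)benzyl]-4-oxobutanoate
Conditions: Me3SiCHN2, PhMe/MeOH (4:1), 0 °C to rt
Reagents that add atoms: (trimethylsilyl)diazomethane, C[Si](C)(C)C=[N+]=[N-]
Why: Esterification with (trimethylsilyl)diazomethane in methanol is a neutral O-methylation of the carboxylic acid that should touch neither the ketone, the aryl silyl ether nor the C8 stereocentre.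

Step 6
Reactants: 12 methyl (R)-4-(3,4-dimethoxyphenyl)-2-[3-methoxy-4-(triisopropylsilyloxy)benzyl]-4-oxobutanoate, 13 formaldehyde (37% aqueous solution)
Product: 16 (3R,4R)-4-(3,4-dimethoxybenzoyl)-3-[3-methoxy-4-(triisopropylsilyloxy)benzyl]dihydrofuran-2(3H)-one, via trimethylsilyl enol ether 14 (not isolated), via hydroxymethyl ketone 15 (not isolated)
Conditions: Me3SiOTf, NEt3, CH2Cl2, 0 °C, volatiles removed; then 37% aq. HCHO, Sc(OTf)3 (10 mol %), THF, rt; then camphorsulfonic acid (5 mol %), CH2Cl2, rt; then DBU (0.25 equiv), 0 °C to rt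
Reagents that add atoms: none
Why: Me3SiOTf/NEt3 enolises only toward C8', the sole enolisable α-carbon of the aryl ketone, because the ester α-hydrogen at C8 is several pKa units less acidic, so silyl enol ether 14 forms with the C8 centre untouched. Sc(OTf)3 then activates aqueous formaldehyde for a Mukaiyama aldol addition (Lewis-acid-catalysed hydroxymethylation of a ketone silyl enol ether is the closest known reaction type), which forges C8'–C9' and stops at mono-addition because the aldol 15 is no longer an enol ether. Under the acid catalyst the primary C9' hydroxyl attacks the C9 methyl ester in a 5-exo-trig acyl substitution, expelling methanol and closing the γ-lactone. The new C8' stereocentre is set under thermodynamic control: it still lies α to the C7' ketone, so catalytic DBU equilibrates it through the ketone enolate until the aroyl group sits trans to the C8 benzyl group, the fixed 8R centre thereby dictating 8'R. The step needs epimerisation at C8' without epimerisation at C8 or β-elimination of the ring oxygen; the first is secured by the much higher acidity of the ketone α-hydrogen compared with the lactone α-hydrogen, the second by the C9'–O bond lying near the nodal plane of the exocyclic enolate (the reverse of a 5-endo-trig closure), so a weak base at low temperature should be enough.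

Step 7
Reactants: 16 (3R,4R)-4-(3,4-dimethoxybenzoyl)-3-[3-methoxy-4-(triisopropylsilyloxy)benzyl]dihydrofuran-2(3H)-one
Product: 17 (3R,4R)-4-[(S)-(3,4-dimethoxyphenyl)(hydroxy)methyl]-3-[3-methoxy-4-(triisopropylsilyloxy)benzyl]dihydrofuran-2(3H)-one
Conditions: LiBH(s-Bu)3, THF, −78 °C; AcOH quench at −78 °C
Reagents that add atoms: none
Why: In this Felkin–Anh-controlled ketone reduction the bulky hydride should attack the aryl ketone anti to the larger C8 branch of C8' and past its hydrogen, which gives the 7'S carbinol, while the cold acidic quench keeps the C7' alkoxide from attacking the lactone carbonyl.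

Step 8
Reactants: 17 (3R,4R)-4-[(S)-(3,4-dimethoxyphenyl)(hydroxy)methyl]-3-[3-methoxy-4-(triisopropylsilyloxy)benzyl]dihydrofuran-2(3H)-one
Product: 18 (3R,4R)-4-[(S)-(3,4-dimethoxyphenyl)(hydroxy)methyl]-3-(4-hydroxy-3-methoxybenzyl)dihydrofuran-2(3H)-one
Conditions: Bu4NF, AcOH (1:1), THF, 0 °C
Reagents that add atoms: none
Why: Fluoride-mediated desilylation of an aryl silyl ether stays fast when buffered with acetic acid, and the buffer should keep the medium too weakly basic for acyl migration to the C7' oxygen and never acidic enough to ionise the electron-rich benzylic alcohol.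

**Compound list**

1 | dihydroferulic acid, 3-(4-hydroxy-3-methoxyphenyl)propanoic acid | COc1cc(CCC(=O)O)ccc1O | starting material
2 | triisopropylsilyl 3-[3-methoxy-4-(triisopropylsilyloxy)phenyl]propanoate | COc1cc(CCC(=O)O[Si](C(C)C)(C(C)C)C(C)C)ccc1O[Si](C(C)C)(C(C)C)C(C)C | intermediate
3 | 3-[3-methoxy-4-(triisopropylsilyloxy)phenyl]propanoic acid | COc1cc(CCC(=O)O)ccc1O[Si](C(C)C)(C(C)C)C(C)C | intermediate
4 | (S)-4-benzyl-2-oxazolidinone | O=C1N[C@@H](Cc2ccccc2)CO1 | starting material
5 | 3-[3-methoxy-4-(triisopropylsilyloxy)phenyl]propanoic pivalic anhydride | COc1cc(CCC(=O)OC(=O)C(C)(C)C)ccc1O[Si](C(C)C)(C(C)C)C(C)C | intermediate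
6 | (S)-4-benzyl-3-{3-[3-methoxy-4-(triisopropylsilyloxy)phenyl]propanoyl}oxazolidin-2-one | COc1cc(CCC(=O)N2[C@@H](Cc3ccccc3)COC2=O)ccc1O[Si](C(C)C)(C(C)C)C(C)C | intermediate
7 | 2-bromo-1-(3,4-dimethoxyphenyl)ethanone | COc1ccc(C(=O)CBr)cc1OC | starting material
8 | sodium Z-enolate of imide 6 | [Na+].[O-]/C(=C\Cc1ccc(O[Si](C(C)C)(C(C)C)C(C)C)c(OC)c1)N1[C@@H](Cc2ccccc2)COC1=O | intermediate
9 | (S)-4-benzyl-3-{(R)-4-(3,4-dimethoxyphenyl)-2-[3-methoxy-4-(triisopropylsilyloxy)benzyl]-4-oxobutanoyl}oxazolidin-2-one | COc1cc(C[C@H](CC(=O)c2ccc(OC)c(OC)c2)C(=O)N2[C@@H](Cc3ccccc3)COC2=O)ccc1O[Si](C(C)C)(C(C)C)C(C)C | intermediate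
10 | lithium (R)-4-(3,4-dimethoxyphenyl)-2-[3-methoxy-4-(triisopropylsilyloxy)benzyl]-4-oxobutaneperoxoate | COc1cc(C[C@H](CC(=O)c2ccc(OC)c(OC)c2)C(=O)O[O-])ccc1O[Si](C(C)C)(C(C)C)C(C)C.[Li+] | intermediate
11 | (R)-4-(3,4-dimethoxyphenyl)-2-[3-methoxy-4-(triisopropylsilyloxy)benzyl]-4-oxobutanoic acid | COc1cc(C[C@H](CC(=O)c2ccc(OC)c(OC)c2)C(=O)O)ccc1O[Si](C(C)C)(C(C)C)C(C)C | intermediate
12 | methyl (R)-4-(3,4-dimethoxyphenyl)-2-[3-methoxy-4-(triisopropylsilyloxy)benzyl]-4-oxobutanoate | COc1cc(C[C@H](CC(=O)c2ccc(OC)c(OC)c2)C(=O)OC)ccc1O[Si](C(C)C)(C(C)C)C(C)C | intermediate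
13 | formaldehyde | C=O | starting material
14 | methyl (2R,3Z)-4-(3,4-dimethoxyphenyl)-2-[3-methoxy-4-(triisopropylsilyloxy)benzyl]-4-(trimethylsilyloxy)but-3-enoate | COc1cc(C[C@H](/C=C(\O[Si](C)(C)C)c2ccc(OC)c(OC)c2)C(=O)OC)ccc1O[Si](C(C)C)(C(C)C)C(C)C | intermediate
15 | methyl (2R)-4-(3,4-dimethoxyphenyl)-3-(hydroxymethyl)-2-[3-methoxy-4-(triisopropylsilyloxy)benzyl]-4-oxobutanoate, both C3 epimers | COc1cc(C[C@H](C(CO)C(=O)c2ccc(OC)c(OC)c2)C(=O)OC)ccc1O[Si](C(C)C)(C(C)C)C(C)C | intermediate
16 | (3R,4R)-4-(3,4-dimethoxybenzoyl)-3-[3-methoxy-4-(triisopropylsilyloxy)benzyl]dihydrofuran-2(3H)-one, trans | COc1cc(C[C@H]2C(=O)OC[C@@H]2C(=O)c2ccc(OC)c(OC)c2)ccc1O[Si](C(C)C)(C(C)C)C(C)C | intermediate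
17 | (3R,4R)-4-[(S)-(3,4-dimethoxyphenyl)(hydroxy)methyl]-3-[3-methoxy-4-(triisopropylsilyloxy)benzyl]dihydrofuran-2(3H)-one | COc1cc(C[C@H]2C(=O)OC[C@@H]2[C@H](O)c2ccc(OC)c(OC)c2)ccc1O[Si](C(C)C)(C(C)C)C(C)C | intermediate
18 | (3R,4R)-4-[(S)-(3,4-dimethoxyphenyl)(hydroxy)methyl]-3-(4-hydroxy-3-methoxybenzyl)dihydrofuran-2(3H)-one (8R,8'R,7'S) | COc1cc(C[C@H]2C(=O)OC[C@@H]2[C@H](O)c2ccc(OC)c(OC)c2)ccc1O | target

**Step count and risks**

Total step count: 8. Longest linear sequence: 8 steps (1 to 18).

Steps most likely to fail: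

Step 6. The silyl enol ether may be hydrolysed back to ketone 12 faster than it adds to formaldehyde in the aqueous medium, and retro-aldol loss of formaldehyde or dehydration of the aldol may compete with ring closure. The fallback replaces the aldol by C-alkylation with a protected formaldehyde equivalent under anhydrous conditions. It sets out from 12 through its silyl enol ether 14, which is alkylated with benzyl chloromethyl ether (ZnBr2 cat., CH2Cl2, 0 °C). This should give methyl (2R)-3-[(benzyloxy)methyl]-4-(3,4-dimethoxyphenyl)-2-[3-methoxy-4-(triisopropylsilyloxy)benzyl]-4-oxobutanoate F1 as C3 epimers. Hydrogenolysis (H2, Pd/C, EtOAc) then frees the primary alcohol. The path comes back to the route at hydroxymethyl ketone 15, which is lactonised with catalytic camphorsulfonic acid and equilibrated with DBU to 16 as in the closing stages of step 6.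

Step 7. Hydride delivery may show insufficient facial selectivity at C7', and the lithium alkoxide may attack the lactone carbonyl and shift the ring to the C7' oxygen before the quench. The fallback changes from substrate control under basic conditions to catalyst control under neutral ones. Compound 16 is reduced with BH3·SMe2 and catalytic (R)-2-methyl-CBS-oxazaborolidine (Corey–Bakshi–Shibata reduction, THF, −20 °C). With the aryl group acting as the large ketone substituent, this catalyst should again give the 7'S carbinol, and the boron-bound oxygen cannot translactonise. The path sets out from 16 and comes back at 17; it makes no new compound, entered below as none F0.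

Step 3. The enolate may deprotonate the acidic α-bromo ketone or add to its carbonyl group instead of displacing bromide, and the ketone product may quench unreacted enolate. The fallback builds the aryl ketone after the stereocentre is set.
- It sets out from 6 through enolate 8, which is alkylated with tert-butyl bromoacetate. This should give tert-butyl (R)-4-[(S)-4-benzyl-2-oxooxazolidin-3-yl]-3-[3-methoxy-4-(triisopropylsilyloxy)benzyl]-4-oxobutanoate F2 with the same facial sense, since the acetate arm outranks the benzyl arm just as the ketone arm does.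
- CF3CO2H in CH2Cl2 removes the tert-butyl group to give (R)-4-[(S)-4-benzyl-2-oxooxazolidin-3-yl]-3-[3-methoxy-4-(triisopropylsilyloxy)benzyl]-4-oxobutanoic acid F3.
- Oxalyl chloride with catalytic DMF converts it into (R)-4-[(S)-4-benzyl-2-oxooxazolidin-3-yl]-3-[3-methoxy-4-(triisopropylsilyloxy)benzyl]-4-oxobutanoyl chloride F4.
- Negishi acylation with (3,4-dimethoxyphenyl)zinc chloride F5 (from 4-bromo-1,2-dimethoxybenzene, Mg, then ZnCl2) and catalytic Pd(PPh3)4 in THF installs the aryl ketone. The path comes back to the route at 9.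

Further compounds
F1 | step 6 | methyl (2R)-3-[(benzyloxy)methyl]-4-(3,4-dimethoxyphenyl)-2-[3-methoxy-4-(triisopropylsilyloxy)benzyl]-4-oxobutanoate, both C3 epimers | COc1cc(C[C@H](C(COCc2ccccc2)C(=O)c2ccc(OC)c(OC)c2)C(=O)OC)ccc1O[Si](C(C)C)(C(C)C)C(C)C
F0 | step 7 | none | none
F2 | step 3 | tert-butyl (R)-4-[(S)-4-benzyl-2-oxooxazolidin-3-yl]-3-[3-methoxy-4-(triisopropylsilyloxy)benzyl]-4-oxobutanoate | COc1cc(C[C@H](CC(=O)OC(C)(C)C)C(=O)N2[C@@H](Cc3ccccc3)COC2=O)ccc1O[Si](C(C)C)(C(C)C)C(C)C
F3 | step 3 | (R)-4-[(S)-4-benzyl-2-oxooxazolidin-3-yl]-3-[3-methoxy-4-(triisopropylsilyloxy)benzyl]-4-oxobutanoic acid | COc1cc(C[C@H](CC(=O)O)C(=O)N2[C@@H](Cc3ccccc3)COC2=O)ccc1O[Si](C(C)C)(C(C)C)C(C)C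
F4 | step 3 | (R)-4-[(S)-4-benzyl-2-oxooxazolidin-3-yl]-3-[3-methoxy-4-(triisopropylsilyloxy)benzyl]-4-oxobutanoyl chloride | COc1cc(C[C@H](CC(=O)Cl)C(=O)N2[C@@H](Cc3ccccc3)COC2=O)ccc1O[Si](C(C)C)(C(C)C)C(C)C
F5 | step 3 | (3,4-dimethoxyphenyl)zinc chloride | COc1ccc([Zn]Cl)cc1OC
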